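**Retrosynthetic overview**
1. Target ⇐ its tert-butyl ester. Pyran ring B is opened by retro-oxa-6π / retro-Knoevenagel (O1–C2 and C4–C4a) to a dearomatised benzoyl trione (ring A) and 3-methylbut-2-enal.
2. Ring A ⇐ [3+3] double Claisen of the 1-phenylbutane-1,3-dione dianion onto a quaternary malonic half-ester (acid carbon → C8a, ester carbon → C7), which carries the half-ester configuration into C8.
3. Half-ester ⇐ prochiral dimethyl malonate by catalyst-controlled mono-saponification: the key acyl C–O bond formation, which creates the C8 stereocentre.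
4. Diester ⇐ dimethyl malonate + prenyl bromide + a (5S)-iodide; the iodide ⇐ Evans deconjugative allylation (side-chain centre) and cross-metathesis with tert-butyl methacrylate (E-enoate).
5. Ring order: carbocyclic ring A (step 8), then 2H-pyran ring B (step 9); the phenyl ring is bought.

Assumption: triketones are written in the tautomer of the target SMILES and CIP descriptors refer to that tautomer; a one-flask sequence counts as one step.

**Route**

Step 1
Reactants: 1 (4S)-4-benzyl-1,3-oxazolidin-2-one; 2 3-methylbut-2-enoyl chloride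
Product: 3 (4S)-4-benzyl-3-(3-methylbut-2-enoyl)-1,3-oxazolidin-2-one
Conditions: n-BuLi (1.05 equiv), THF, −78 °C; then 2, −78 → 0 °C
Reagents that add atoms: 3-methylbut-2-enoyl chloride (2), CC(C)=CC(=O)Cl
Why: N-acylation of the lithiated oxazolidinone by the acid chloride (Evans imide formation), no new stereocentre.

Step 2
Reactants: 3 senecioyl imide; 4 allyl iodide (3-iodoprop-1-ene)
Product: 5 (4S)-4-benzyl-3-[(2S)-2-(prop-1-en-2-yl)pent-4-enoyl]-1,3-oxazolidin-2-one
Conditions: NaN(SiMe3)2 (1.05 equiv), THF, −78 °C, 1 h; 4 (3 equiv), −78 → −45 °C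
Reagents that add atoms: allyl iodide (4), C=CCI
Why: Evans asymmetric alkylation in its deconjugative form: γ-deprotonation gives the chelated Z-dienolate, which is allylated at the α-carbon on the face opposite the benzyl group, setting the (2S) centre that becomes the side-chain stereocentre of the target.

Step 3
Reactants: 5 allylated imide
Product: 6 (2S)-2-(prop-1-en-2-yl)pent-4-en-1-ol
Conditions: LiBH4 (1.5 equiv), H2O (1.5 equiv), Et2O, 0 °C
Reagents that add atoms: none
Why: Reductive cleavage of the N-acyl oxazolidinone by borohydride leaves both alkenes and the α-centre untouched and returns the auxiliary.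

Step 4
Reactants: 6 dienol; 7 tert-butyl methacrylate
Product: 8 tert-butyl (2E,5S)-5-(hydroxymethyl)-2,6-dimethylhepta-2,6-dienoate
Conditions: 7 (10 equiv), second-generation Hoveyda–Grubbs catalyst RuCl2(H2IMes)(=CH-C6H4-2-OiPr) (5 mol %), CH2Cl2, 40 °C
Reagents that add atoms: tert-butyl methacrylate (7), C=C(C)C(=O)OC(C)(C)C
Why: Olefin cross-metathesis of the terminal alkene with a methacrylate gives the trisubstituted enoate with thermodynamic E-selectivity, while the α-branched 1,1-disubstituted isopropenyl group does not react.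

Step 5
Reactants: 8 hydroxy enoate
Product: 9 tert-butyl (2E,5S)-5-(iodomethyl)-2,6-dimethylhepta-2,6-dienoate
Conditions: PPh3, imidazole, I2, CH2Cl2, 0 → 25 °C
Reagents that add atoms: iodine, II
Why: Appel iodination of a primary alcohol (SN2 at CH2), stereocentre not involved.

Step 6
Reactants: 9 iodide; 10 dimethyl malonate; 11 prenyl bromide (1-bromo-3-methylbut-2-ene)
Product: 13 dimethyl 2-[(2R,4E)-6-tert-butoxy-5-methyl-6-oxo-2-(prop-1-en-2-yl)hex-4-en-1-yl]-2-(3-methylbut-2-en-1-yl)propanedioate, via monoalkyl malonate 12 (not isolated)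
Conditions: 10 (1.2 equiv), NaH (1.2 equiv), DMF, 0 → 60 °C; then NaH (1.3 equiv), 11 (1.5 equiv), 0 → 25 °C
Reagents that add atoms: dimethyl malonate (10), COC(=O)CC(=O)OC; prenyl bromide (11), CC(C)=CCBr
Why: Malonic ester synthesis with two successive SN2 alkylations, the β-branched iodide on the unhindered malonate first and the reactive allylic bromide second to build the quaternary carbon, which is still prochiral (two identical esters), so no stereocentre is created here.

Step 7
Reactants: 13 prochiral diester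
Product: 14 (2R)-2-[(2R,4E)-6-tert-butoxy-5-methyl-6-oxo-2-(prop-1-en-2-yl)hex-4-en-1-yl]-2-(methoxycarbonyl)-5-methylhex-4-enoic acid
Conditions: N-benzylcinchonidinium or N-benzylcinchoninium bromide carrying a 9-[3,5-bis(trifluoromethyl)phenyl]urea in place of the 9-hydroxyl (bifunctional phase-transfer catalyst, 10 mol %; pseudoenantiomer chosen for the R quaternary centre of 14), 50% aq. KOH (1.5 equiv), toluene, 0 → 20 °C; then 1 M HCl
Reagents that add atoms: potassium hydroxide, [K+].[OH-]
Why: Proposed new method: chiral ion-pair-controlled desymmetrising mono-saponification of a prochiral 2,2-dialkylmalonate, in which the urea N–H pair binds the two ester carbonyls and holds the malonate against the quinuclidinium, so that the ammonium-paired hydroxide adds to the pro-S ester along the trajectory that passes the flat unbranched prenyl group instead of the β-branched (2R) chain, and the carboxylate formed is protected from a second hydrolysis while the tert-butyl ester is inert; this acyl C–O bond formation sets the quaternary stereocentre (2R here, 8S in the target), the closest known reaction types being the selective monohydrolysis of symmetric diesters with aqueous KOH, asymmetric phase-transfer ester hydrolysis and esterase desymmetrisation of dialkylmalonates; the choice between the pseudoenantiomeric catalysts has to allow for any substrate bias from the side-chain centre.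

Step 8
Reactants: 14 half-ester; 15 1-phenylbutane-1,3-dione
Product: 18 tert-butyl (2E,5R)-5-{[(1S)-3-benzoyl-2-hydroxy-1-(3-methylbut-2-en-1-yl)-4,6-dioxocyclohex-2-en-1-yl]methyl}-2,6-dimethylhepta-2,6-dienoate, via acyl imidazolide 16 (not isolated), via triketo ester 17 (not isolated)
Conditions: 14, CDI (1.1 equiv), THF, 25 °C; add to 15 (3.2 equiv) + LiN(iPr)2 (6.4 equiv), THF, −78 → 50 °C; then 1 M HCl
Reagents that add atoms: 1-phenylbutane-1,3-dione (15), CC(=O)CC(=O)c1ccccc1
Why: Biomimetic polyketide-type assembly: the terminal carbanion of the β-diketone dianion is acylated by the acyl imidazolide (far more electrophilic than the hindered methyl ester) and the internal diketone carbon then closes ring A by intramolecular Claisen condensation onto the methyl ester; because the acid carbon becomes C-8a and the ester carbon C-7, the configuration from step 7 is carried unchanged into the ring.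

Step 9
Reactants: 18 benzoyl trione; 19 3-methylbut-2-enal
Product: 21 tert-butyl (2E,5R)-5-{[(8S)-6-benzoyl-7-hydroxy-2,2-dimethyl-8-(3-methylbut-2-en-1-yl)-5-oxo-5,8-dihydro-2H-chromen-8-yl]methyl}-2,6-dimethylhepta-2,6-dienoate, via oxatriene 20 (not isolated)
Conditions: 19 (2 equiv), ethylenediammonium diacetate (20 mol %), toluene, 80 °C
Reagents that add atoms: 3-methylbut-2-enal (19), CC(C)=CC=O
Why: Knoevenagel condensation at the only enolisable ring carbon followed by oxa-6π electrocyclisation (formal [3+3] chromenylation) forms the pyran C–O bond; closure is expected at the C-8a oxygen, which is not tied up in the hydrogen-bonded benzoyl chelate (the analogue of para-oxygen closure in acylphloroglucinols), and no stereocentre is formed.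

Step 10
Reactants: 21 tert-butyl ester
Product: 23 (2E,5R)-5-{[(8S)-6-benzoyl-7-hydroxy-2,2-dimethyl-8-(3-methylbut-2-en-1-yl)-5-oxo-5,8-dihydro-2H-chromen-8-yl]methyl}-2,6-dimethylhepta-2,6-dienoic acid, via bis-silyl derivative 22 (not isolated)
Conditions: Me3SiOTf (4 equiv), 2,6-lutidine (6 equiv), CH2Cl2, 0 °C; then aq. citric acid, MeOH
Reagents that add atoms: none
Why: Silyl-triflate-mediated tert-butyl ester cleavage (loss of isobutene through the silyl ester) under buffered non-protic conditions spares the prenyl, isopropenyl and 2H-pyran units, and the aqueous work-up frees the acid and the enol without touching either stereocentre.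

**Compound list**
1 | (4S)-4-benzyl-1,3-oxazolidin-2-one | O=C1N[C@@H](Cc2ccccc2)CO1 | starting material
2 | 3-methylbut-2-enoyl chloride | CC(C)=CC(=O)Cl | starting material
3 | (4S)-4-benzyl-3-(3-methylbut-2-enoyl)-1,3-oxazolidin-2-one | CC(C)=CC(=O)N1[C@@H](Cc2ccccc2)COC1=O | intermediate
4 | allyl iodide (3-iodoprop-1-ene) | C=CCI | starting material
5 | (4S)-4-benzyl-3-[(2S)-2-(prop-1-en-2-yl)pent-4-enoyl]-1,3-oxazolidin-2-one | C=C(C)[C@H](CC=C)C(=O)N1[C@@H](Cc2ccccc2)COC1=O | intermediate
6 | (2S)-2-(prop-1-en-2-yl)pent-4-en-1-ol | C=C(C)[C@H](CC=C)CO | intermediate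
7 | tert-butyl methacrylate (tert-butyl 2-methylprop-2-enoate) | C=C(C)C(=O)OC(C)(C)C | starting material
8 | tert-butyl (2E,5S)-5-(hydroxymethyl)-2,6-dimethylhepta-2,6-dienoate | C=C(C)[C@H](C/C=C(\C)C(=O)OC(C)(C)C)CO | intermediate
9 | tert-butyl (2E,5S)-5-(iodomethyl)-2,6-dimethylhepta-2,6-dienoate | C=C(C)[C@H](C/C=C(\C)C(=O)OC(C)(C)C)CI | intermediate
10 | dimethyl malonate (dimethyl propanedioate) | COC(=O)CC(=O)OC | starting material
11 | prenyl bromide (1-bromo-3-methylbut-2-ene) | CC(C)=CCBr | starting material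
12 | dimethyl 2-[(2R,4E)-6-tert-butoxy-5-methyl-6-oxo-2-(prop-1-en-2-yl)hex-4-en-1-yl]propanedioate | C=C(C)[C@H](C/C=C(\C)C(=O)OC(C)(C)C)CC(C(=O)OC)C(=O)OC | intermediate (not isolated)
13 | dimethyl 2-[(2R,4E)-6-tert-butoxy-5-methyl-6-oxo-2-(prop-1-en-2-yl)hex-4-en-1-yl]-2-(3-methylbut-2-en-1-yl)propanedioate (prochiral at C-2) | C=C(C)[C@H](C/C=C(\C)C(=O)OC(C)(C)C)CC(CC=C(C)C)(C(=O)OC)C(=O)OC | intermediate
14 | (2R)-2-[(2R,4E)-6-tert-butoxy-5-methyl-6-oxo-2-(prop-1-en-2-yl)hex-4-en-1-yl]-2-(methoxycarbonyl)-5-methylhex-4-enoic acid | C=C(C)[C@H](C/C=C(\C)C(=O)OC(C)(C)C)C[C@@](C(=O)O)(CC=C(C)C)C(=O)OC | intermediate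
15 | 1-phenylbutane-1,3-dione | CC(=O)CC(=O)c1ccccc1 | starting material
16 | acyl imidazolide of 14 (carboxyl replaced by 1H-imidazol-1-ylcarbonyl, same configuration) | C=C(C)[C@H](C/C=C(\C)C(=O)OC(C)(C)C)C[C@@](C(=O)n1ccnc1)(CC=C(C)C)C(=O)OC | intermediate (not isolated)
17 | methyl (2R)-2-[(2R,4E)-6-tert-butoxy-5-methyl-6-oxo-2-(prop-1-en-2-yl)hex-4-en-1-yl]-2-(3-methylbut-2-en-1-yl)-3,5,7-trioxo-7-phenylheptanoate | C=C(C)[C@H](C/C=C(\C)C(=O)OC(C)(C)C)C[C@@](C(=O)CC(=O)CC(=O)c1ccccc1)(CC=C(C)C)C(=O)OC | intermediate (not isolated)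
18 | tert-butyl (2E,5R)-5-{[(1S)-3-benzoyl-2-hydroxy-1-(3-methylbut-2-en-1-yl)-4,6-dioxocyclohex-2-en-1-yl]methyl}-2,6-dimethylhepta-2,6-dienoate | C=C(C)[C@H](C/C=C(\C)C(=O)OC(C)(C)C)C[C@@]1(CC=C(C)C)C(O)=C(C(=O)c2ccccc2)C(=O)CC1=O | intermediate
19 | 3-methylbut-2-enal | CC(C)=CC=O | starting material
20 | tert-butyl (2E,5R)-5-{[(1S)-3-benzoyl-2-hydroxy-5-(3-methylbut-2-en-1-ylidene)-1-(3-methylbut-2-en-1-yl)-4,6-dioxocyclohex-2-en-1-yl]methyl}-2,6-dimethylhepta-2,6-dienoate (dienyl arm cis to the C-6 carbonyl) | C=C(C)[C@H](C/C=C(\C)C(=O)OC(C)(C)C)C[C@@]1(CC=C(C)C)C(O)=C(C(=O)c2ccccc2)C(=O)/C(=C/C=C(C)C)C1=O | intermediate (not isolated)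
21 | tert-butyl (2E,5R)-5-{[(8S)-6-benzoyl-7-hydroxy-2,2-dimethyl-8-(3-methylbut-2-en-1-yl)-5-oxo-5,8-dihydro-2H-chromen-8-yl]methyl}-2,6-dimethylhepta-2,6-dienoate | C=C(C)[C@H](C/C=C(\C)C(=O)OC(C)(C)C)C[C@@]1(CC=C(C)C)C(O)=C(C(=O)c2ccccc2)C(=O)C2=C1OC(C)(C)C=C2 | intermediate
22 | trimethylsilyl ester and 7-O-trimethylsilyl enol ether of 23 (same configuration) | C=C(C)[C@H](C/C=C(\C)C(=O)O[Si](C)(C)C)C[C@@]1(CC=C(C)C)C(O[Si](C)(C)C)=C(C(=O)c2ccccc2)C(=O)C2=C1OC(C)(C)C=C2 | intermediate (not isolated)
23 | (2E,5R)-5-{[(8S)-6-benzoyl-7-hydroxy-2,2-dimethyl-8-(3-methylbut-2-en-1-yl)-5-oxo-5,8-dihydro-2H-chromen-8-yl]methyl}-2,6-dimethylhepta-2,6-dienoic acid (CNP0333091.1) | C=C(C)[C@H](C/C=C(\C)C(=O)O)C[C@@]1(CC=C(C)C)C(O)=C(C(=O)c2ccccc2)C(=O)C2=C1OC(C)(C)C=C2 | target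

**Step count**
Total steps: 10. Longest linear sequence: 10 steps (1 + 2 → 23).

**Three steps most likely to fail**

Step 7 (the proposed new method). The catalyst has to distinguish a prenyl group from a β-branched alkyl group, so the diastereomer ratio may be low, and the hindered ester may react slowly. Fallback, known chemistry: starting from 13, unselective mono-saponification with KOH (1.1 equiv) in THF–water at 0 °C gives 14 together with the (2S)-epimeric half-ester F1 in about equal amounts. Because the side-chain centre is fixed these are diastereomers; they are separated by preparative HPLC or by crystallisation of their (S)-1-phenylethylammonium salts, and pure 14 rejoins the route at step 8.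

Step 8. The one-flask acylation/Claisen closure may stop at the open chain or give the enol lactone instead of ring A. Fallback: starting from 14, the acid is converted under neutral conditions with 1-chloro-N,N,2-trimethylprop-1-en-1-amine (CH2Cl2, 0 °C) into the acid chloride F2. This acylates (1Z)-1-phenyl-1,3-bis(trimethylsilyloxy)buta-1,3-diene F3 (made from 15 by two successive silylations) at its terminal carbon (CH2Cl2, −78 → 20 °C, aqueous work-up), so that triketo ester 17 is isolated. Ring A is then closed in a separate operation with Mg(OMe)2 in MeOH (Claisen cyclisation), returning to the route at 18.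

Step 9. The condensation of the acidic, hindered trione may be sluggish, or the pyran may close on the wrong oxygen. Fallback: starting from 18, C-prenylation of the ring CH2 (C-5 of the cyclohexene ring) with prenyl bromide 11 and aqueous KOH at 0 °C gives the 5-C-prenyl trione F4. DDQ in toluene at 80 °C then effects the dehydrogenative cyclisation of the prenyl enol (through the same 1-oxatriene) and returns to the route at 21.

**Further compounds**
F1 | step 7 | (2S)-2-[(2R,4E)-6-tert-butoxy-5-methyl-6-oxo-2-(prop-1-en-2-yl)hex-4-en-1-yl]-2-(methoxycarbonyl)-5-methylhex-4-enoic acid (C-2 epimer of 14) | C=C(C)[C@H](C/C=C(\C)C(=O)OC(C)(C)C)C[C@](C(=O)O)(CC=C(C)C)C(=O)OC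
F2 | step 8 | acid chloride of 14 (carboxyl replaced by chlorocarbonyl, same configuration) | C=C(C)[C@H](C/C=C(\C)C(=O)OC(C)(C)C)C[C@@](C(=O)Cl)(CC=C(C)C)C(=O)OC
F3 | step 8 | (1Z)-1-phenyl-1,3-bis(trimethylsilyloxy)buta-1,3-diene | C=C(O[Si](C)(C)C)/C=C(\O[Si](C)(C)C)c1ccccc1
F4 | step 9 | 5-C-(3-methylbut-2-en-1-yl) derivative of 18 (dienol form, same configuration) | C=C(C)[C@H](C/C=C(\C)C(=O)OC(C)(C)C)C[C@@]1(CC=C(C)C)C(O)=C(C(=O)c2ccccc2)C(=O)C(CC=C(C)C)=C1O
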